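How long are the chains in the flask after 30 h, and how much X has reacted by then?

| flask | X | E | remark | time |
|---|---|---|---|---|
| south | 0.40 M | 10 mol% | run made earlier |  |
| south-west | 0.60 M | 10 mol% | run made earlier |  |
| east | 0.80 M | 5 mol% | run made earlier |  |
| flask | 0.80 M | 10 mol% |  | 30 h |

- south (time / h: Z / %, X / %): 5.00: 0.4, 72.5; 10.0: 3.1, 51.2; 15.0: 4.4, 36.4; 20.0: 5.3, 26.3; 25.0: 7.0, 18.2; 30.0: 8.6, 12.6
- south-west (time / h: Z / %, X / %): 5.00: 1.7, 72.2; 10.0: 3.1, 50.9; 15.0: 6.4, 35.6; 20.0: 7.5, 24.7; 25.0: 10.1, 16.8; 30.0: 11.8, 10.7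
- east (time / h: Z / %, X / %): 2.50: 0.2, 86.1; 8.00: 2.3, 59.4; 15.0: 3.7, 37.7; 20.0: 5.5, 26.2; 30.0: 6.3, 12.5

(each reading ± 0.5 percentage points)

- the average divides the monomer in chains by the number of chains begun, living and dead together
- the earlier runs do not show the number of chains; that part of a forecast is a guess

- average number of monomer units in a chain (chains begun, living or dead) at 30 h
- part of the X that has reacted at 30 h

A bench rule serves a flask in which each E begins one chain and each reacted X joins one: chain length equals X charged per E charged, here 10.0. Its border appears at the fork that a reacted X meets, into Z or elsewhere. At the last readings, Z divided by reacted X gives 9.84 % in south, 13.2 % in south-west and 7.20 % in east, each less than one, so the rule fails as it stands.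

These readings, with their scatter, rise with E in molar terms: the summed shares over the summed E charges give 2.16 M⁻¹. For the flask's 0.0800 M of E, that gives 17.3 %, the fork chance, the selectivity: the chance that a reacted X ends as Z. Taking the reacted part from south-west, 89.3 %, this reckoning gives the flask a chain length of 1.54 if each E begins a chain, and longer chains if fewer do.

The forecast gives 91 % reacted and a length of 2.5, longer than the 1.54 of the reckoning above, with the remark “Chains are unknown.”

The flask gives 89.9 % reacted and a length of 3.20.

    X + J → G + Z (k = 6.10 × 10⁻⁴ M⁻¹ s⁻¹)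
    X + G → Z + G, rate k2*[G]*[X] (k = 1.50 × 10⁻⁴ M⁻¹ s⁻¹)
    X → D (k = 1.70 × 10⁻⁵ s⁻¹)
    E ⇌ J (K = 0.490, k = 7.60 × 10⁻⁶ s⁻¹)
    J → L (k = 2.40 × 10⁻⁵ s⁻¹)

In the flask, the loss of X to D had done half of its turnover up to 30 h by 7.99 h, while the making of Z had 3.0 % of its turnover up to 30 h behind it after 3.00 h. At 30.0 h, Z made up 15.3 % of the reacted X, against the reckoned fork chance of 17.3 %, and G stood at 0.0345 M, which is 43.1 % of the E charged. A neighbouring flask with the same charges, read at 3.0 d, holds Z at 16.9 % with 99.8 % reacted, a share of 16.9 %, and its chains average 3.27.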